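The numbers in the tables are calculated with constants of no real substance, noise included.

1. Watch the isomer. The flasks alpha, beta, gamma and theta are to be ranked by the share of target in all that became target or isomer of the product.

| flask | starting material | catalyst | temperature | remark | time |
|---|---|---|---|---|---|
| north-west | 32 mM | 11 µM | 40 °C | run made earlier |  |
| alpha | 16 mM | 11 µM | 40 °C |  | 2.5 d |
| beta | 16 mM | 11 µM | 65 °C |  | 2.5 d |
| gamma | 16 mM | 11 µM |  | at 65 °C until 12 h, from then on at 15 °C | 2.5 d |
| theta | 16 mM | 11 µM | 15 °C |  | 2.5 d |

north-west run (percent of the starting material charged)

| time / h | target / % | isomer of the product / % |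
|---|---|---|
| 2.50 | 36.1 | 0 |
| 5.00 | 54.3 | 3.7 |
| 8.00 | 65.0 | 4.2 |
| 10.0 | 66.3 | 8.2 |
| 12.0 | 68.5 | 9.5 |

(scatter of a reading: 1 percentage point)

1. the best flask by share of target in all that became target or isomer of the product; "all alike" if 1.5 percentage points covers them all (alpha / beta / gamma / theta / all alike)
2. share of target in all that became target or isomer of the product, alpha
3. share of target in all that became target or isomer of the product, beta
4. share of target in all that became target or isomer of the product, gamma
5. share of target in all that became target or isomer of the product, theta

- the earlier runs do not show what temperature does; that part of a forecast is a guess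

2. In the north-west run the isomer lags behind the target, so I take target as its source. Adding up target over time to the last reading gives 6.03 h of the whole charge standing as target, and that produced 9.5% of isomer, so I get 0.0157 h⁻¹, the leak constant: isomer gained per hour for each unit of target standing.

3. If the leak runs one way, the share in alpha is exp(−leak constant · time), or 39.0%. But that sends target towards nothing, and a north-west share still at 87.8% cannot show whether isomer returns. So I take the symmetric case as the zero of the scale: with target and isomer equally stable, share = (1 + exp(−2 · leak constant · time))/2, which gives 57.6%.

4. But target does not stand there from the start. Its average age at the last reading puts the delay at 4.27 h, which is shorter than the 2.5 d of alpha. Taking it off the clock, I commit to 58.6% for alpha, assuming that a first-order leak ignores the halved charge. Temperature is unread, so I guess that colder leaks slower and that theta leads.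

5. The forecast, which holds that “this looks like a consecutive reaction”, names theta and gives 48% for alpha, where I reckon higher, then 10% for beta, 30% for gamma and 93% for theta.

6. The flasks give theta as best: alpha 64.0%, beta 84.6%, gamma 85.3%, theta 98.4%.

    starting material + catalyst ⇌ target + catalyst, rate k1*[starting material]*[catalyst] forward; the back reaction follows from the equilibrium constant (K = 3.90, k = 18000 M⁻¹ h⁻¹, Ea = 48.0 kJ mol⁻¹, ΔH = −15.0 kJ mol⁻¹)
    target ⇌ isomer of the product (K = 0.710, k = 0.0160 h⁻¹, Ea = 113 kJ mol⁻¹, ΔH = −48.0 kJ mol⁻¹)
    (constants at 40 °C)

In theta, target and isomer relax by that step alone, both ways together, with a half-life of 60.7 d, longer than the 2.5 d of the flask, which is kinetic control. Theta's target, rising through 64.5% to 80.0%, adds up to 31.3 h and yields 1.26% of isomer, so its leak constant is 4.02 × 10⁻⁴ h⁻¹, smaller than the north-west reading by a factor of 39.2. A neighbouring flask, like theta but with 0.0027 mM of catalyst, a quarter of theta's, ends with 42.2% target. Taking that rise as straight gives 12.7 h, hence 0.509% of isomer. That neighbouring flask holds 0.523% of isomer, and its share of target is 98.8%.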